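The fraction of a charge found as target plus isomer of the product at 4.00 h is 54.5% in north-west and 4.70% in south-west, and that fraction times the charge comes out nearly the same in both.

| setting | north-west | south-west | summer | dawn | dusk | winter | midnight |
|---|---|---|---|---|---|---|---|
| solid substrate | 0.016 M | 0.19 M | 0.020 M | 0.040 M | 0.080 M | 0.15 M | 0.30 M |
| remark | run made earlier | run made earlier |  |  |  |  |  |
| time |  |  | 4.0 h | 4.0 h | 4.0 h | 4.0 h | 4.0 h |

| run | time / h | target / % | isomer of the product / % |
|---|---|---|---|
| north-west | 0.333 | 0.5 | 0.4 |
| north-west | 0.500 | 1.2 | 0.9 |
| north-west | 0.833 | 3.5 | 2.0 |
| north-west | 1.33 | 7.3 | 4.9 |
| north-west | 2.50 | 18.5 | 10.9 |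
| north-west | 4.00 | 32.2 | 22.3 |
| south-west | 0.250 | 0.3 | 0.1 |
| south-west | 0.833 | 0.4 | 0 |
| south-west | 1.33 | 1.1 | 0.6 |
| south-west | 2.00 | 1.4 | 0.6 |
| south-west | 3.00 | 1.5 | 1.7 |
| south-west | 4.00 | 2.7 | 2.0 |

(each reading ± 0.3 percentage points)

- as a solid, counted per litre of solution: solid substrate
- the numbers in the tables scatter with a standard deviation of 0.3 percentage points
- at the start none of the solid substrate is in solution
- "hardly changes" means that all values lie within two and a half points (for a concentration: within two and a half percent of the largest)

- share of target in all that became target or isomer of the product or third isomer for summer, dawn, dusk, winter, midnight, in this order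
- the course of these numbers from the first flask to the last (rises all the way / falls, then rises / falls all the way / rises, then falls / hardly changes)

1. North-west's first reading gives 0.0270 /h of its charge, while its mean up to the last reading is 0.136 /h. The rate starts lower than that mean, and none of the solid is in solution at the start.

2. The two runs differ in their charge. South-west's mean is 0.0118 /h, lower by a factor of 11.5, and its charge is larger by a factor of 11.9. Across these two runs the formation per litre reads as zero order in the charge.

3. Over the whole run this slowing adds up. The two values of fraction times charge average 0.00882 M, and I call this the reach: the fraction of a charge in target plus isomer of the product at 4.00 h, multiplied by the charge. A flask's fraction is its reach over its charge, so I expect 44.1% for summer and 2.94% for midnight. Summer's charge covers the reach.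

4. With one rate per litre, I expect one proportion of products. Target is 59.1% of the two shown products in north-west, but the third isomer goes unread and any of it lowers the share. I commit to a flat row below that value.

5. The forecast puts the row at 60%, above my ceiling, with the course hardly changes, since “all five flasks run under the same solution conditions”.

6. The flask gives 49.9% for summer and 49.9% for midnight, and the course is hardly changes.

    starting material ⇌ third isomer (K = 0.590, k = 0.00210 /min)
    starting material ⇌ isomer of the product (K = 9.40, k = 0.00340 /min)
    starting material ⇌ target (K = 2.10, k = 0.00630 /min)
    solid substrate ⇌ starting material, rate k4*(cs4 - [starting material]) while solid is left; crystals form when [starting material] > cs4 (solubility = 17.0 mM, k = 0.00570 /min)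

Summer at 4.00 h holds 44.4% of its charge in target plus isomer of the product, where the reach gave 44.1%; midnight holds 2.96%, where it gave 2.94%. In summer, half of the dissolving up to the asked time is done by 1.79 h, earlier than half of the step from starting material to target, at 2.29 h. At the asked time, summer's starting material is still made 1.14 times faster than it is used up, each step taken net, and it stands at 32.1% of the charge.

All runs stem from a simulated flask with made-up constants; scatter was added.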